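**Retrosynthetic overview**

- Target 21 is the C9 p-coumarate of a trans-(2R,3S)-2-aryl-2,3-dihydrobenzofuran. The last disconnections are the three silyl ethers and the C9–O acyl bond, giving alcohol 16 and O-silylated p-coumaric acid 19; the C9 alcohol comes from methyl ester 15.
- The strategy rests on the C2–C3 bond of the dihydrofuran ring (O1, C2, C3, C3a, C7a). C2 is a benzylic ether carbon bearing the guaiacyl ring, and C3 bears the C9 carbon, so C3 can be a carbene carbon flanked by ring A and the C9 ester. Cutting C2–C3 gives the O-benzyl aryldiazoacetate 13.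
- 13 comes from arylacetate 12 by diazo transfer. The CH2CO2Me arm comes from an ortho-allyl group, placed by aromatic Claisen rearrangement of the allyl ether of commercial dihydroconiferyl alcohol 1. The benzylic ether comes from vanillin-derived alcohol 7.
- Both benzene rings are bought. The only ring made is the dihydrofuran ring, closed in step 11 with a phthalimido-tert-leucinate dirhodium catalyst, which suits methylene insertion better than a prolinate catalyst alone. C2 is set by the catalyst and C3 by base equilibration.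

Key step: step 11

Remark (assumption): Rh2(S-PTTL)4, dirhodium tetrakis[N-phthaloyl-(S)-tert-leucinate], is taken to give the 2R configuration by analogy with simpler 2-benzyloxyphenyl diazoacetates; if a check on 15 shows 2S, Rh2(R-PTTL)4 is used in the same way.

**Route**

Step 1
Reactants: 1 3-(4-hydroxy-3-methoxyphenyl)propan-1-ol (dihydroconiferyl alcohol)
Product: 2 3-[3-methoxy-4-(prop-2-en-1-yloxy)phenyl]propan-1-ol
Conditions: allyl bromide, K2CO3, acetone, reflux
Reagents that add atoms: allyl bromide, C=CCBr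
Why: Williamson ether synthesis in which K2CO3 deprotonates only the phenol, so the aliphatic alcohol should stay free.

Step 2
Reactants: 2 3-[3-methoxy-4-(prop-2-en-1-yloxy)phenyl]propan-1-ol
Product: 3 tert-butyl{3-[3-methoxy-4-(prop-2-en-1-yloxy)phenyl]propoxy}diphenylsilane
Conditions: TBDPSCl, imidazole, CH2Cl2, 0 °C to rt
Reagents that add atoms: tert-butyl(chloro)diphenylsilane, CC(C)(C)[Si](Cl)(c1ccccc1)c1ccccc1
Why: Imidazole-promoted silylation of the only free hydroxyl gives a silyl ether robust enough for the thermal and oxidative steps that follow.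

Step 3
Reactants: 3 tert-butyl{3-[3-methoxy-4-(prop-2-en-1-yloxy)phenyl]propoxy}diphenylsilane
Product: 4 2-methoxy-6-(prop-2-en-1-yl)-4-[3-(tert-butyldiphenylsilyloxy)propyl]phenol
Conditions: N,N-diethylaniline, 200 °C, sealed tube, argon
Reagents that add atoms: none
Why: Aromatic Claisen rearrangement, a [3,3]-sigmatropic shift followed by tautomerisation; only the ortho carbon without the methoxy group can rearomatise and the para position is blocked, so one phenol should result.

Step 4
Reactants: 5 vanillin (4-hydroxy-3-methoxybenzaldehyde)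
Product: 6 3-methoxy-4-(triisopropylsilyloxy)benzaldehyde
Conditions: TIPSCl, imidazole, DMF, rt
Reagents that add atoms: chlorotri(propan-2-yl)silane, CC(C)[Si](Cl)(C(C)C)C(C)C
Why: Phenol silylation; the bulky triisopropylsilyl ether resists the mildly basic and nucleophilic steps ahead better than smaller aryl silyl ethers.

Step 5
Reactants: 6 3-methoxy-4-(triisopropylsilyloxy)benzaldehyde
Product: 7 [3-methoxy-4-(triisopropylsilyloxy)phenyl]methanol
Conditions: NaBH4, THF/MeOH, 0 °C
Reagents that add atoms: none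
Why: Borohydride reduction of the aldehyde to the benzylic alcohol, with the aryl silyl ether stable at 0 °C.

Step 6
Reactants: 4 2-methoxy-6-(prop-2-en-1-yl)-4-[3-(tert-butyldiphenylsilyloxy)propyl]phenol; 7 [3-methoxy-4-(triisopropylsilyloxy)phenyl]methanol
Product: 8 tert-butyl[3-(3-methoxy-4-{[3-methoxy-4-(triisopropylsilyloxy)phenyl]methoxy}-5-(prop-2-en-1-yl)phenyl)propoxy]diphenylsilane
Conditions: PPh3, DIAD, THF, 0 °C to rt
Reagents that add atoms: none
Why: Mitsunobu etherification in which the phenoxide displaces the benzylic oxyphosphonium under neutral conditions that spare both silyl ethers and the allyl group.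

Step 7
Reactants: 8 tert-butyl[3-(3-methoxy-4-{[3-methoxy-4-(triisopropylsilyloxy)phenyl]methoxy}-5-(prop-2-en-1-yl)phenyl)propoxy]diphenylsilane
Product: 10 2-(3-methoxy-2-{[3-methoxy-4-(triisopropylsilyloxy)phenyl]methoxy}-5-[3-(tert-butyldiphenylsilyloxy)propyl]phenyl)acetaldehyde, via vicinal diol 9 (not isolated)
Conditions: OsO4 (2 mol %), NaIO4, 2,6-lutidine, dioxane/H2O (3:1), rt
Reagents that add atoms: osmium tetroxide, O=[Os](=O)(=O)=O; sodium periodate, [Na+].[O-]I(=O)(=O)=O
Why: Lemieux–Johnson oxidative cleavage of the only alkene, with 2,6-lutidine limiting over-oxidation; the arenes, the benzylic ether and the silyl ethers are inert to both oxidants.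

Step 8
Reactants: 10 2-(3-methoxy-2-{[3-methoxy-4-(triisopropylsilyloxy)phenyl]methoxy}-5-[3-(tert-butyldiphenylsilyloxy)propyl]phenyl)acetaldehyde
Product: 11 2-(3-methoxy-2-{[3-methoxy-4-(triisopropylsilyloxy)phenyl]methoxy}-5-[3-(tert-butyldiphenylsilyloxy)propyl]phenyl)acetic acid
Conditions: NaClO2, NaH2PO4, 2-methyl-2-butene, t-BuOH/H2O, 0 °C to rt
Reagents that add atoms: sodium chlorite, [Na+].[O-]Cl=O
Why: Pinnick oxidation of the crude aldehyde at about pH 4, with excess 2-methyl-2-butene trapping hypochlorous acid before it can chlorinate the electron-rich rings.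

Step 9
Reactants: 11 2-(3-methoxy-2-{[3-methoxy-4-(triisopropylsilyloxy)phenyl]methoxy}-5-[3-(tert-butyldiphenylsilyloxy)propyl]phenyl)acetic acid
Product: 12 methyl 2-(3-methoxy-2-{[3-methoxy-4-(triisopropylsilyloxy)phenyl]methoxy}-5-[3-(tert-butyldiphenylsilyloxy)propyl]phenyl)acetate
Conditions: TMSCHN2, toluene/MeOH (4:1), 0 °C
Reagents that add atoms: (trimethylsilyl)diazomethane, C[Si](C)(C)C=[N+]=[N-]
Why: Methyl esterification of the acid with trimethylsilyldiazomethane in methanol is fast and neutral, so the aryl silyl ether is not exposed to base.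

Step 10
Reactants: 12 methyl 2-(3-methoxy-2-{[3-methoxy-4-(triisopropylsilyloxy)phenyl]methoxy}-5-[3-(tert-butyldiphenylsilyloxy)propyl]phenyl)acetate
Product: 13 methyl 2-diazo-2-(3-methoxy-2-{[3-methoxy-4-(triisopropylsilyloxy)phenyl]methoxy}-5-[3-(tert-butyldiphenylsilyloxy)propyl]phenyl)acetate
Conditions: p-ABSA, DBU, dry MeCN, 0 °C to rt
Reagents that add atoms: 4-acetamidobenzenesulfonyl azide, CC(=O)Nc1ccc(cc1)S(=O)(=O)N=[N+]=[N-]
Why: Regitz diazo transfer, in which the DBU-generated arylacetate enolate attacks the terminal azide nitrogen and expels the sulfonamide, the standard access to aryldiazoacetates.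

Step 11
Reactants: 13 methyl 2-diazo-2-(3-methoxy-2-{[3-methoxy-4-(triisopropylsilyloxy)phenyl]methoxy}-5-[3-(tert-butyldiphenylsilyloxy)propyl]phenyl)acetate
Product: 15 methyl (2R,3R)-5-[3-(tert-butyldiphenylsilyloxy)propyl]-7-methoxy-2-[3-methoxy-4-(triisopropylsilyloxy)phenyl]-2,3-dihydro-1-benzofuran-3-carboxylate (trans), via cis ester 14 (not isolated)
Conditions: Rh2(S-PTTL)4 (1 mol %), toluene, −60 °C, slow addition of 13; then DBU, rt
Reagents that add atoms: none
Why: Rh2(S-PTTL)4 takes up the diazo carbon of 13, N2 leaves, and the electrophilic dirhodium carbene at the future C3, with ring A as donor and the ester as acceptor, inserts into one of the two enantiotopic hydrogens of the O–CH2–aryl group through a concerted, asynchronous three-centre transition state with hydride-transfer character, forming the C2–C3 bond. The closest known reaction is the enantioselective intramolecular C–H insertion of methyl 2-(2-benzyloxyphenyl)-2-diazoacetates under N-phthaloyl amino acid dirhodium carboxylates, which gives cis-2-aryl-2,3-dihydrobenzofuran-3-carboxylates. The dihydrofuran ring (O1, C2, C3, C3a, C7a) closes by 1,5-insertion, the only mode that puts an activated C–H bond within reach of the carbene. C2 is set by the chiral carboxylate ligands, which tell the two benzylic hydrogens apart, and C3, formed cis under kinetic control, is then equilibrated by DBU through the ester enolate to the more stable trans (2R,3R) ester without touching C2. The step needs site selectivity and chemoselectivity over carbene dimerisation and addition to the guaiacyl ring: the C2–H bond is activated by both the ether oxygen and the para-silyloxy aryl group, and slow addition at −60 °C keeps the diazo concentration low. Ring opening of the enolate by loss of the phenoxide is not expected, because the C2–O bond lies close to the nodal plane of the enolate π system.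

Step 12
Reactants: 15 methyl (2R,3R)-5-[3-(tert-butyldiphenylsilyloxy)propyl]-7-methoxy-2-[3-methoxy-4-(triisopropylsilyloxy)phenyl]-2,3-dihydro-1-benzofuran-3-carboxylate
Product: 16 {(2R,3S)-5-[3-(tert-butyldiphenylsilyloxy)propyl]-7-methoxy-2-[3-methoxy-4-(triisopropylsilyloxy)phenyl]-2,3-dihydro-1-benzofuran-3-yl}methanol
Conditions: i-Bu2AlH, CH2Cl2, −78 to 0 °C; aq. potassium sodium tartrate
Reagents that add atoms: none
Why: Ester reduction with the Lewis acidic, weakly basic i-Bu2AlH should give the primary alcohol without enolising C3, so no beta-elimination of the ring oxygen is expected; the descriptor at C3 becomes S only through the change in substituent priorities.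

Step 13
Reactants: 17 p-coumaric acid ((E)-3-(4-hydroxyphenyl)prop-2-enoic acid)
Product: 19 (E)-3-[4-(tert-butyldimethylsilyloxy)phenyl]prop-2-enoic acid, via bis-silylated coumarate 18 (not isolated)
Conditions: TBSCl (2.3 equiv), imidazole, DMF, rt; then AcOH/THF/H2O, rt
Reagents that add atoms: tert-butyl(chloro)dimethylsilane, CC(C)(C)[Si](C)(C)Cl
Why: Double silylation followed by selective hydrolysis of the much more labile silyl ester under mild aqueous acid should leave the aryl silyl ether and the E alkene intact.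

Step 14
Reactants: 16 {(2R,3S)-5-[3-(tert-butyldiphenylsilyloxy)propyl]-7-methoxy-2-[3-methoxy-4-(triisopropylsilyloxy)phenyl]-2,3-dihydro-1-benzofuran-3-yl}methanol; 19 (E)-3-[4-(tert-butyldimethylsilyloxy)phenyl]prop-2-enoic acid
Product: 20 {(2R,3S)-5-[3-(tert-butyldiphenylsilyloxy)propyl]-7-methoxy-2-[3-methoxy-4-(triisopropylsilyloxy)phenyl]-2,3-dihydro-1-benzofuran-3-yl}methyl (E)-3-[4-(tert-butyldimethylsilyloxy)phenyl]prop-2-enoate
Conditions: DCC, DMAP (cat.), CH2Cl2, 0 °C to rt
Reagents that add atoms: none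
Why: Steglich esterification, in which DCC activates the acid and DMAP transfers the acyl group to the only free hydroxyl of 16; neither stereocentre is alpha to a carbonyl any longer, so both are fixed.

Step 15
Reactants: 20 {(2R,3S)-5-[3-(tert-butyldiphenylsilyloxy)propyl]-7-methoxy-2-[3-methoxy-4-(triisopropylsilyloxy)phenyl]-2,3-dihydro-1-benzofuran-3-yl}methyl (E)-3-[4-(tert-butyldimethylsilyloxy)phenyl]prop-2-enoate
Product: 21 [(2R,3S)-2-(4-hydroxy-3-methoxyphenyl)-5-(3-hydroxypropyl)-7-methoxy-2,3-dihydro-1-benzofuran-3-yl]methyl (E)-3-(4-hydroxyphenyl)prop-2-enoate (CNP0202924.1)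
Conditions: Bu4NF/AcOH (1:1, excess), THF, 0 °C to rt
Reagents that add atoms: none
Why: Fluoride cleavage of all three Si–O bonds, buffered with acetic acid so that the freed phenols are not held as phenoxides, which could open the ring at C2 through a para-quinone methide or attack the cinnamate ester.

**Compound list**

1 | 3-(4-hydroxy-3-methoxyphenyl)propan-1-ol (dihydroconiferyl alcohol) | COc1cc(CCCO)ccc1O | starting material
2 | 3-[3-methoxy-4-(prop-2-en-1-yloxy)phenyl]propan-1-ol | COc1cc(CCCO)ccc1OCC=C | intermediate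
3 | tert-butyl{3-[3-methoxy-4-(prop-2-en-1-yloxy)phenyl]propoxy}diphenylsilane | COc1cc(CCCO[Si](c2ccccc2)(c2ccccc2)C(C)(C)C)ccc1OCC=C | intermediate
4 | 2-methoxy-6-(prop-2-en-1-yl)-4-[3-(tert-butyldiphenylsilyloxy)propyl]phenol | COc1cc(CCCO[Si](c2ccccc2)(c2ccccc2)C(C)(C)C)cc(CC=C)c1O | intermediate
5 | vanillin (4-hydroxy-3-methoxybenzaldehyde) | COc1cc(C=O)ccc1O | starting material
6 | 3-methoxy-4-(triisopropylsilyloxy)benzaldehyde | COc1cc(C=O)ccc1O[Si](C(C)C)(C(C)C)C(C)C | intermediate
7 | [3-methoxy-4-(triisopropylsilyloxy)phenyl]methanol | COc1cc(CO)ccc1O[Si](C(C)C)(C(C)C)C(C)C | intermediate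
8 | tert-butyl[3-(3-methoxy-4-{[3-methoxy-4-(triisopropylsilyloxy)phenyl]methoxy}-5-(prop-2-en-1-yl)phenyl)propoxy]diphenylsilane | COc1cc(COc2c(CC=C)cc(CCCO[Si](c3ccccc3)(c3ccccc3)C(C)(C)C)cc2OC)ccc1O[Si](C(C)C)(C(C)C)C(C)C | intermediate
9 | 3-(3-methoxy-2-{[3-methoxy-4-(triisopropylsilyloxy)phenyl]methoxy}-5-[3-(tert-butyldiphenylsilyloxy)propyl]phenyl)propane-1,2-diol (both configurations at the carbinol carbon) | COc1cc(COc2c(CC(O)CO)cc(CCCO[Si](c3ccccc3)(c3ccccc3)C(C)(C)C)cc2OC)ccc1O[Si](C(C)C)(C(C)C)C(C)C | intermediate (not isolated)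
10 | 2-(3-methoxy-2-{[3-methoxy-4-(triisopropylsilyloxy)phenyl]methoxy}-5-[3-(tert-butyldiphenylsilyloxy)propyl]phenyl)acetaldehyde | COc1cc(COc2c(CC=O)cc(CCCO[Si](c3ccccc3)(c3ccccc3)C(C)(C)C)cc2OC)ccc1O[Si](C(C)C)(C(C)C)C(C)C | intermediate
11 | 2-(3-methoxy-2-{[3-methoxy-4-(triisopropylsilyloxy)phenyl]methoxy}-5-[3-(tert-butyldiphenylsilyloxy)propyl]phenyl)acetic acid | COc1cc(COc2c(CC(=O)O)cc(CCCO[Si](c3ccccc3)(c3ccccc3)C(C)(C)C)cc2OC)ccc1O[Si](C(C)C)(C(C)C)C(C)C | intermediate
12 | methyl 2-(3-methoxy-2-{[3-methoxy-4-(triisopropylsilyloxy)phenyl]methoxy}-5-[3-(tert-butyldiphenylsilyloxy)propyl]phenyl)acetate | COC(=O)Cc1cc(CCCO[Si](c2ccccc2)(c2ccccc2)C(C)(C)C)cc(OC)c1OCc1ccc(O[Si](C(C)C)(C(C)C)C(C)C)c(OC)c1 | intermediate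
13 | methyl 2-diazo-2-(3-methoxy-2-{[3-methoxy-4-(triisopropylsilyloxy)phenyl]methoxy}-5-[3-(tert-butyldiphenylsilyloxy)propyl]phenyl)acetate | COC(=O)C(=[N+]=[N-])c1cc(CCCO[Si](c2ccccc2)(c2ccccc2)C(C)(C)C)cc(OC)c1OCc1ccc(O[Si](C(C)C)(C(C)C)C(C)C)c(OC)c1 | intermediate (key-step precursor)
14 | methyl (2R,3S)-5-[3-(tert-butyldiphenylsilyloxy)propyl]-7-methoxy-2-[3-methoxy-4-(triisopropylsilyloxy)phenyl]-2,3-dihydro-1-benzofuran-3-carboxylate (cis) | COc1cc([C@@H]2Oc3c(OC)cc(CCCO[Si](c4ccccc4)(c4ccccc4)C(C)(C)C)cc3[C@@H]2C(=O)OC)ccc1O[Si](C(C)C)(C(C)C)C(C)C | intermediate (not isolated)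
15 | methyl (2R,3R)-5-[3-(tert-butyldiphenylsilyloxy)propyl]-7-methoxy-2-[3-methoxy-4-(triisopropylsilyloxy)phenyl]-2,3-dihydro-1-benzofuran-3-carboxylate (trans) | COc1cc([C@@H]2Oc3c(OC)cc(CCCO[Si](c4ccccc4)(c4ccccc4)C(C)(C)C)cc3[C@H]2C(=O)OC)ccc1O[Si](C(C)C)(C(C)C)C(C)C | intermediate (key-step product)
16 | {(2R,3S)-5-[3-(tert-butyldiphenylsilyloxy)propyl]-7-methoxy-2-[3-methoxy-4-(triisopropylsilyloxy)phenyl]-2,3-dihydro-1-benzofuran-3-yl}methanol | COc1cc([C@@H]2Oc3c(OC)cc(CCCO[Si](c4ccccc4)(c4ccccc4)C(C)(C)C)cc3[C@H]2CO)ccc1O[Si](C(C)C)(C(C)C)C(C)C | intermediate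
17 | p-coumaric acid ((E)-3-(4-hydroxyphenyl)prop-2-enoic acid) | OC(=O)/C=C/c1ccc(O)cc1 | starting material
18 | tert-butyldimethylsilyl (E)-3-[4-(tert-butyldimethylsilyloxy)phenyl]prop-2-enoate | CC(C)(C)[Si](C)(C)OC(=O)/C=C/c1ccc(O[Si](C)(C)C(C)(C)C)cc1 | intermediate (not isolated)
19 | (E)-3-[4-(tert-butyldimethylsilyloxy)phenyl]prop-2-enoic acid | OC(=O)/C=C/c1ccc(O[Si](C)(C)C(C)(C)C)cc1 | intermediate
20 | {(2R,3S)-5-[3-(tert-butyldiphenylsilyloxy)propyl]-7-methoxy-2-[3-methoxy-4-(triisopropylsilyloxy)phenyl]-2,3-dihydro-1-benzofuran-3-yl}methyl (E)-3-[4-(tert-butyldimethylsilyloxy)phenyl]prop-2-enoate | COc1cc([C@@H]2Oc3c(OC)cc(CCCO[Si](c4ccccc4)(c4ccccc4)C(C)(C)C)cc3[C@H]2COC(=O)/C=C/c2ccc(O[Si](C)(C)C(C)(C)C)cc2)ccc1O[Si](C(C)C)(C(C)C)C(C)C | intermediate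
21 | [(2R,3S)-2-(4-hydroxy-3-methoxyphenyl)-5-(3-hydroxypropyl)-7-methoxy-2,3-dihydro-1-benzofuran-3-yl]methyl (E)-3-(4-hydroxyphenyl)prop-2-enoate (CNP0202924.1) | COc1cc([C@@H]2Oc3c(OC)cc(CCCO)cc3[C@H]2COC(=O)/C=C/c2ccc(O)cc2)ccc1O | target

**Step count**

Total: 15 steps. Longest linear sequence: 12 steps (1 → 2 → 3 → 4 → 8 → 10 → 11 → 12 → 13 → 15 → 16 → 20 → 21; steps 1, 2, 3, 6, 7, 8, 9, 10, 11, 12, 14, 15).

**Steps most likely to fail**

1. Step 11 (carbene C–H insertion and equilibration).
- What may go wrong: the very electron-rich benzylic position may favour a stepwise hydride transfer and so erode enantioselectivity; the carbene may dimerise or attack the guaiacyl ring; the cis to trans equilibration may be incomplete or accompanied by enolate-driven ring opening.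
- Fallback, from acid 11 back to alcohol 16: stereocontrol is shared between a covalently bound lactamide auxiliary and a prolinate catalyst, a matched combination known for 2-aryl-7-alkoxy-dihydrobenzofuran-3-carboxylates and used here with the auxiliary in the mirror-image series needed for 2R. Methyl (R)-lactate is warmed with pyrrolidine to give (R)-2-hydroxy-1-(pyrrolidin-1-yl)propan-1-one F1. Acid 11 is esterified with it (DCC, DMAP, CH2Cl2) to the (R)-lactamide arylacetate F2. Diazo transfer (p-ABSA, DBU, MeCN) gives the (R)-lactamide aryldiazoacetate F3. Decomposition with the matched enantiomer of Rh2(DOSP)4, dirhodium tetrakis[N-(4-dodecylbenzenesulfonyl)prolinate], in CH2Cl2, followed if needed by the same DBU equilibration, should give the trans (2R,3R) lactamide ester F4. Its minor stereoisomers are diastereomers and can be removed by chromatography or crystallisation. LiBH4 in THF then reduces the ester, releases the auxiliary and gives 16.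

2. Step 15 (global desilylation).
- What may go wrong: the primary tert-butyldiphenylsilyl ether may cleave slowly under buffered fluoride, and the longer exposure could allow phenoxide-triggered opening of the ring at C2 or cleavage of the cinnamate ester.
- Fallback, from 20 to target 21: the single global step is replaced by a staged, orthogonal unmasking in which no phenoxide is formed. KHF2 in MeOH/THF at rt, a reagent selective for aryl silyl ethers, should give the bis-phenol that still bears the primary silyl ether, [(2R,3S)-5-[3-(tert-butyldiphenylsilyloxy)propyl]-2-(4-hydroxy-3-methoxyphenyl)-7-methoxy-2,3-dihydro-1-benzofuran-3-yl]methyl (E)-3-(4-hydroxyphenyl)prop-2-enoate F5. The remaining alkyl silyl ether is then removed under acidic fluoride (HF·pyridine, pyridine/THF, 0 °C to rt) to give 21.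

3. Step 6 (Mitsunobu etherification).
- What may go wrong: O-alkylation of the doubly ortho-substituted phenol may be slow, and the electron-rich benzylic oxyphosphonium may ionise, leading to C-benzylation or capture by the hydrazide.
- Fallback, from alcohol 7 (with phenol 4) back to ether 8: the redox condensation is replaced by a Williamson alkylation. Alcohol 7 is converted under Appel conditions (CBr4, PPh3, CH2Cl2, 0 °C) into [4-(bromomethyl)-2-methoxyphenoxy]tri(propan-2-yl)silane F6, which is used crude to alkylate phenol 4 (Cs2CO3, MeCN, rt) to give 8.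

**Further compounds**

F1 | step 11 | (R)-2-hydroxy-1-(pyrrolidin-1-yl)propan-1-one | C[C@@H](O)C(=O)N1CCCC1
F2 | step 11 | (R)-1-oxo-1-(pyrrolidin-1-yl)propan-2-yl 2-(3-methoxy-2-{[3-methoxy-4-(triisopropylsilyloxy)phenyl]methoxy}-5-[3-(tert-butyldiphenylsilyloxy)propyl]phenyl)acetate | C[C@@H](OC(=O)Cc1cc(CCCO[Si](c2ccccc2)(c2ccccc2)C(C)(C)C)cc(OC)c1OCc1ccc(O[Si](C(C)C)(C(C)C)C(C)C)c(OC)c1)C(=O)N1CCCC1
F3 | step 11 | (R)-1-oxo-1-(pyrrolidin-1-yl)propan-2-yl 2-diazo-2-(3-methoxy-2-{[3-methoxy-4-(triisopropylsilyloxy)phenyl]methoxy}-5-[3-(tert-butyldiphenylsilyloxy)propyl]phenyl)acetate | C[C@@H](OC(=O)C(=[N+]=[N-])c1cc(CCCO[Si](c2ccccc2)(c2ccccc2)C(C)(C)C)cc(OC)c1OCc1ccc(O[Si](C(C)C)(C(C)C)C(C)C)c(OC)c1)C(=O)N1CCCC1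
F4 | step 11 | (R)-1-oxo-1-(pyrrolidin-1-yl)propan-2-yl (2R,3R)-5-[3-(tert-butyldiphenylsilyloxy)propyl]-7-methoxy-2-[3-methoxy-4-(triisopropylsilyloxy)phenyl]-2,3-dihydro-1-benzofuran-3-carboxylate (trans) | COc1cc([C@@H]2Oc3c(OC)cc(CCCO[Si](c4ccccc4)(c4ccccc4)C(C)(C)C)cc3[C@H]2C(=O)O[C@H](C)C(=O)N2CCCC2)ccc1O[Si](C(C)C)(C(C)C)C(C)C
F5 | step 15 | [(2R,3S)-5-[3-(tert-butyldiphenylsilyloxy)propyl]-2-(4-hydroxy-3-methoxyphenyl)-7-methoxy-2,3-dihydro-1-benzofuran-3-yl]methyl (E)-3-(4-hydroxyphenyl)prop-2-enoate | COc1cc([C@@H]2Oc3c(OC)cc(CCCO[Si](c4ccccc4)(c4ccccc4)C(C)(C)C)cc3[C@H]2COC(=O)/C=C/c2ccc(O)cc2)ccc1O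
F6 | step 6 | [4-(bromomethyl)-2-methoxyphenoxy]tri(propan-2-yl)silane | COc1cc(CBr)ccc1O[Si](C(C)C)(C(C)C)C(C)C
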